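**Retrosynthetic overview**
- Kukoamine B comes from one global hydrogenation of a hexa-protected bis-cinnamamide (2 C=C saturated, 4 O-benzyl and 2 N-Cbz groups removed).
- That amide comes from double N-acylation of an N1,N9-bis-Cbz spermine (free N4-H and N12-H2) with two equivalents of 3,4-bis(benzyloxy)cinnamoyl chloride.
- The cinnamic acid comes from dehydration and saponification of a β-hydroxy ester, itself made by the key intermolecular aldol addition of the ethyl acetate lithium enolate to 3,4-bis(benzyloxy)benzaldehyde (the Cα–Cβ bond of each dihydrocaffeoyl unit).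
- The spermine core is built by two stepwise reductive aminations (N9–C, then N4–C) from 4-aminobutan-1-ol, a Boc-aminopropanal and mono-Cbz-1,3-diaminopropane, with Cbz put on N9 and Boc taken off N12.
- No ring is formed anywhere; both benzene rings are bought in the aldehyde.

Assumption: the target has no stereocentre and no C=C bond, so it is a single achiral compound and no stereocontrol is needed; it is isolated as the free base. Spermine locants used below: N1–(CH2)3–N4–(CH2)4–N9–(CH2)3–N12, where N1 ends as the free NH2.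

**Route**

Step 1
Reactants: 1 ethyl acetate; 2 3,4-bis(benzyloxy)benzaldehyde
Product: 4 ethyl (±)-3-[3,4-bis(benzyloxy)phenyl]-3-hydroxypropanoate, via lithium enolate of ethyl acetate 3 (not isolated)
Conditions: LDA (1.1 equiv, commercial solution), THF, −78 °C, add 1 (1.1 equiv), 30 min; then 2, −78 °C, 1 h; sat. aq NH4Cl at −78 °C
Reagents that add atoms: none
Why: Directed intermolecular aldol addition of a preformed lithium ester enolate to a non-enolisable aldehyde forges the Cα–Cβ bond of the acyl unit; the new carbinol centre is racemic and is destroyed in step 2, so no stereocontrol is needed.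

Step 2
Reactants: 4 ethyl (±)-3-[3,4-bis(benzyloxy)phenyl]-3-hydroxypropanoate
Product: 6 ethyl (E)-3-[3,4-bis(benzyloxy)phenyl]prop-2-enoate, via benzylic mesylate 5 (not isolated)
Conditions: MsCl (1.3 equiv), Et3N (3 equiv), CH2Cl2, 0 °C; then DBU (2 equiv), 0 °C → rt
Reagents that add atoms: none
Why: Mesylation followed by base-induced E1cB β-elimination gives the conjugated cinnamate as the thermodynamically favoured E isomer and removes the racemic centre; benzyl ethers are inert.

Step 3
Reactants: 6 ethyl (E)-3-[3,4-bis(benzyloxy)phenyl]prop-2-enoate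
Product: 7 (E)-3-[3,4-bis(benzyloxy)phenyl]prop-2-enoic acid
Conditions: LiOH·H2O (3 equiv), THF/MeOH/H2O 3:1:1, 40 °C; then 1 M HCl to pH 2, filter
Reagents that add atoms: lithium hydroxide, [Li+].[OH-]
Why: Ester saponification leaves the benzyl ethers and the alkene untouched, and the acid precipitates on acidification.

Step 4
Reactants: 8 4-aminobutan-1-ol; 9 tert-butyl (3-oxopropyl)carbamate
Product: 11 tert-butyl {3-[(4-hydroxybutyl)amino]propyl}carbamate, via hydroxybutyl aldimine 10 (not isolated)
Conditions: 8 (1.1 equiv), 9, MeOH, 3 Å MS, rt, 2 h; then NaBH4 (1.5 equiv), 0 °C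
Reagents that add atoms: none
Why: Stepwise reductive amination; the aldimine is fully formed before NaBH4 is added, so the primary amine is mono-alkylated and the Boc group and free alcohol are untouched.

Step 5
Reactants: 11 tert-butyl {3-[(4-hydroxybutyl)amino]propyl}carbamate
Product: 12 benzyl {3-[(tert-butoxycarbonyl)amino]propyl}(4-hydroxybutyl)carbamate
Conditions: CbzCl (1.05 equiv), NaHCO3, THF/H2O 1:1, 0 °C → rt
Reagents that add atoms: benzyl chloroformate, O=C(Cl)OCc1ccccc1
Why: Schotten–Baumann N-acylation; under aqueous bicarbonate the secondary amine reacts far faster than the primary alcohol or the Boc-NH, so only N9 is protected.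

Step 6
Reactants: 12 benzyl {3-[(tert-butoxycarbonyl)amino]propyl}(4-hydroxybutyl)carbamate
Product: 13 benzyl {3-[(tert-butoxycarbonyl)amino]propyl}(4-oxobutyl)carbamate
Conditions: Dess–Martin periodinane (1.3 equiv), CH2Cl2, 0 °C → rt; Na2S2O3/NaHCO3 work-up; used at once
Reagents that add atoms: none
Why: Dess–Martin oxidation stops at the aldehyde under near-neutral conditions that spare both carbamates, and the fully substituted carbamate nitrogen cannot cyclise onto the aldehyde.

Step 7
Reactants: 13 benzyl {3-[(tert-butoxycarbonyl)amino]propyl}(4-oxobutyl)carbamate; 14 benzyl (3-aminopropyl)carbamate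
Product: 16 N1,N9-bis(benzyloxycarbonyl)-N12-(tert-butoxycarbonyl)spermine, via Cbz-aminopropyl aldimine 15 (not isolated)
Conditions: 14 (2.0 equiv, free base), MeOH, 3 Å MS, rt, 2 h; then NaBH4 (1.5 equiv), 0 °C; chromatography (CH2Cl2/MeOH/NH3)
Reagents that add atoms: none
Why: Stepwise reductive amination with the cheap amine in excess converts all the aldehyde to the imine before reduction, which suppresses dialkylation; NaBH4 does not touch carbamates.

Step 8
Reactants: 16 N1,N9-bis(benzyloxycarbonyl)-N12-(tert-butoxycarbonyl)spermine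
Product: 17 N1,N9-bis(benzyloxycarbonyl)spermine dihydrochloride (salt at N4 and N12)
Conditions: 4 M HCl in dioxane, CH2Cl2, 0 °C → rt; evaporate
Reagents that add atoms: hydrogen chloride, Cl
Why: Acidolytic Boc cleavage (loss of the tert-butyl cation, then decarboxylation) is orthogonal to Cbz, which is stable to anhydrous HCl at room temperature.

Step 9
Reactants: 7 (E)-3-[3,4-bis(benzyloxy)phenyl]prop-2-enoic acid (2.3 equiv); 17 N1,N9-bis(benzyloxycarbonyl)spermine dihydrochloride
Product: 19 N1,N9-bis(benzyloxycarbonyl)-N4,N12-bis{(E)-3-[3,4-bis(benzyloxy)phenyl]prop-2-enoyl}spermine, via cinnamoyl chloride 18 (not isolated)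
Conditions: 7, (COCl)2 (1.2 equiv per acid), DMF (cat.), CH2Cl2, 0 °C → rt, evaporate; then 17, Et3N (6 equiv), CH2Cl2, 0 °C → rt
Reagents that add atoms: none
Why: Acid chloride formation and N-acylation; the cinnamoyl chloride has no α-hydrogen and acylates both the primary N12 and the secondary N4 amine, while the carbamate NH groups are too weakly nucleophilic to react.

Step 10
Reactants: 19 N1,N9-bis(benzyloxycarbonyl)-N4,N12-bis{(E)-3-[3,4-bis(benzyloxy)phenyl]prop-2-enoyl}spermine
Product: 20 kukoamine B
Conditions: H2 (4 bar), 20% Pd(OH)2/C, MeOH/THF 1:1, rt; filter through Celite under Ar, evaporate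
Reagents that add atoms: none
Why: One-pot catalytic hydrogenation and hydrogenolysis saturates both conjugated C=C bonds, cleaves the four aryl benzyl ethers to toluene and the two Cbz groups to toluene and CO2, and leaves amide and alkyl C–N bonds intact.

**Compound list**
1 | ethyl acetate | CCOC(C)=O | starting material
2 | 3,4-bis(benzyloxy)benzaldehyde | O=Cc1ccc(OCc2ccccc2)c(OCc2ccccc2)c1 | starting material
3 | lithium enolate of ethyl acetate | C=C(O[Li])OCC | intermediate
4 | ethyl (±)-3-[3,4-bis(benzyloxy)phenyl]-3-hydroxypropanoate (racemic) | CCOC(=O)CC(O)c1ccc(OCc2ccccc2)c(OCc2ccccc2)c1 | intermediate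
5 | ethyl (±)-3-[3,4-bis(benzyloxy)phenyl]-3-(methylsulfonyloxy)propanoate | CCOC(=O)CC(OS(C)(=O)=O)c1ccc(OCc2ccccc2)c(OCc2ccccc2)c1 | intermediate
6 | ethyl (E)-3-[3,4-bis(benzyloxy)phenyl]prop-2-enoate | CCOC(=O)/C=C/c1ccc(OCc2ccccc2)c(OCc2ccccc2)c1 | intermediate
7 | (E)-3-[3,4-bis(benzyloxy)phenyl]prop-2-enoic acid | OC(=O)/C=C/c1ccc(OCc2ccccc2)c(OCc2ccccc2)c1 | intermediate
8 | 4-aminobutan-1-ol | NCCCCO | starting material
9 | tert-butyl (3-oxopropyl)carbamate | CC(C)(C)OC(=O)NCCC=O | starting material
10 | tert-butyl (E)-{3-[(4-hydroxybutyl)imino]propyl}carbamate | CC(C)(C)OC(=O)NCC/C=N/CCCCO | intermediate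
11 | tert-butyl {3-[(4-hydroxybutyl)amino]propyl}carbamate | CC(C)(C)OC(=O)NCCCNCCCCO | intermediate
12 | benzyl {3-[(tert-butoxycarbonyl)amino]propyl}(4-hydroxybutyl)carbamate | CC(C)(C)OC(=O)NCCCN(CCCCO)C(=O)OCc1ccccc1 | intermediate
13 | benzyl {3-[(tert-butoxycarbonyl)amino]propyl}(4-oxobutyl)carbamate | CC(C)(C)OC(=O)NCCCN(CCCC=O)C(=O)OCc1ccccc1 | intermediate
14 | benzyl (3-aminopropyl)carbamate | NCCCNC(=O)OCc1ccccc1 | starting material
15 | aldimine of 13 with 14 (E) | CC(C)(C)OC(=O)NCCCN(CCC/C=N/CCCNC(=O)OCc1ccccc1)C(=O)OCc1ccccc1 | intermediate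
16 | N1,N9-bis(benzyloxycarbonyl)-N12-(tert-butoxycarbonyl)spermine | CC(C)(C)OC(=O)NCCCN(CCCCNCCCNC(=O)OCc1ccccc1)C(=O)OCc1ccccc1 | intermediate
17 | N1,N9-bis(benzyloxycarbonyl)spermine dihydrochloride | Cl.Cl.NCCCN(CCCCNCCCNC(=O)OCc1ccccc1)C(=O)OCc1ccccc1 | intermediate
18 | (E)-3-[3,4-bis(benzyloxy)phenyl]prop-2-enoyl chloride | ClC(=O)/C=C/c1ccc(OCc2ccccc2)c(OCc2ccccc2)c1 | intermediate
19 | N1,N9-bis(benzyloxycarbonyl)-N4,N12-bis{(E)-3-[3,4-bis(benzyloxy)phenyl]prop-2-enoyl}spermine | O=C(/C=C/c1ccc(OCc2ccccc2)c(OCc2ccccc2)c1)NCCCN(CCCCN(CCCNC(=O)OCc1ccccc1)C(=O)/C=C/c1ccc(OCc2ccccc2)c(OCc2ccccc2)c1)C(=O)OCc1ccccc1 | intermediate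
20 | kukoamine B, N4,N12-bis[3-(3,4-dihydroxyphenyl)propanoyl]spermine | NCCCN(CCCCNCCCNC(=O)CCc1ccc(O)c(O)c1)C(=O)CCc1ccc(O)c(O)c1 | target

**Totals**
Total step count: 10. Longest linear sequence: 7 steps (steps 4, 5, 6, 7, 8, 9, 10); the acid branch (steps 1–3) joins at step 9.

**Three steps most likely to fail, with fallbacks**

Step 4. The β-carbamoyl aldehyde 9 can eliminate or self-condense, and the polar amino alcohol 11 is awkward to purify. The fallback sets out from 8 and comes back at 11. Aza-Michael addition of 8 to acrylonitrile (MeOH, 0 °C → rt) gives 3-[(4-hydroxybutyl)amino]propanenitrile F1 as a clean mono-adduct. Hydrogenation of the nitrile over Raney nickel in NH3/MeOH gives 4-[(3-aminopropyl)amino]butan-1-ol F2. tert-Butyl phenyl carbonate (EtOH, rt) then carbamoylates only the primary amine, sparing the secondary amine and the alcohol, and delivers 11.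

Step 7. Over-alkylation to the tertiary amine is possible and aldehyde 13 is labile. The fallback sets out from alcohol 12 (so step 6 is skipped) and amine 14, and comes back at 16. Amine 14 is sulfonylated with 2-nitrobenzenesulfonyl chloride/Et3N to give benzyl {3-[(2-nitrophenyl)sulfonylamino]propyl}carbamate F3. A Fukuyama–Mitsunobu alkylation of F3 with 12 (PPh3, DIAD, THF) can only mono-alkylate and gives N1,N9-bis(benzyloxycarbonyl)-N12-(tert-butoxycarbonyl)-N4-(2-nitrophenylsulfonyl)spermine F4. Thiolysis (PhSH, K2CO3, DMF) removes the nosyl group and returns 16.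

Step 10. Eight reductions are needed in one pot, the freed polyamine can poison palladium, and the catechol-amine product is air-sensitive. The fallback sets out from 19 and comes back at 20. All six benzyl-type groups are first removed without hydrogen using BCl3 with pentamethylbenzene as benzyl-cation scavenger (CH2Cl2, −78 °C → rt, MeOH quench). This gives N4,N12-bis[(E)-3-(3,4-dihydroxyphenyl)prop-2-enoyl]spermine F5, handled as its hydrochloride. With the amines protonated and no hydrogenolysis left to do, the two cinnamoyl C=C bonds are then saturated (H2, Pd/C, MeOH/H2O) and the salt is neutralised to give 20.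

**Further compounds**
F1 | step 4 | 3-[(4-hydroxybutyl)amino]propanenitrile | N#CCCNCCCCO
F2 | step 4 | 4-[(3-aminopropyl)amino]butan-1-ol | NCCCNCCCCO
F3 | step 7 | benzyl {3-[(2-nitrophenyl)sulfonylamino]propyl}carbamate | O=C(OCc1ccccc1)NCCCNS(=O)(=O)c1ccccc1[N+](=O)[O-]
F4 | step 7 | N1,N9-bis(benzyloxycarbonyl)-N12-(tert-butoxycarbonyl)-N4-(2-nitrophenylsulfonyl)spermine | CC(C)(C)OC(=O)NCCCN(CCCCN(CCCNC(=O)OCc1ccccc1)S(=O)(=O)c1ccccc1[N+](=O)[O-])C(=O)OCc1ccccc1
F5 | step 10 | N4,N12-bis[(E)-3-(3,4-dihydroxyphenyl)prop-2-enoyl]spermine | NCCCN(CCCCNCCCNC(=O)/C=C/c1ccc(O)c(O)c1)C(=O)/C=C/c1ccc(O)c(O)c1
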